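**Retrosynthetic overview**
1. Target 22 ⇒ aldol adduct 21 (LiBH4 removes the auxiliary and both acetates) ⇒ Evans syn-glycolate aldol of furofuran imide 20 with vanillin acetate 6, which sets the threo (7S,8S) side chain last.
2. Furofuran 20 ⇒ bicyclic lactol 18 + 2,6-dimethoxyphenol 9, by Friedel–Crafts C-arylation at the lactol carbon (sets C7′).
3. Lactol 18 ⇒ aldehyde 12 + racemic triol 15, by a Prins–pinacol ring contraction (dioxolane → tetrahydropyranyl cation → oxolane). Ring A forms first; ring B closes second by lactolisation.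
4. 12 ⇒ vanillin 5 + bromoacetyl imide 11; 5 ⇐ catechol 1; 9 ⇐ phenol 7; 15 ⇐ cross-metathesis of 13 and 14.

Assumption: descriptors follow the SMILES, i.e. a (7S,8S)-threo arylglycerol ether on a (7R,8S,7′R,8′S) furofuran (lignan numbering).

Shorthand: Xc = (4R)-4-benzyl-2-oxo-1,3-oxazolidin-3-yl; G = 3-methoxy-4-[2-oxo-2-(Xc)ethoxy]phenyl.

**Route**

Step 1
Reactants: 1 catechol
Product: 2 guaiacol (2-methoxyphenol)
Conditions: MeI (1.0 equiv), K2CO3, acetone, 56 °C; guaiacol separated from catechol and veratrole by distillation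
Reagents that add atoms: iodomethane, CI
Why: Williamson mono-O-methylation of a symmetrical diphenol, where one equivalent of MeI gives mainly the mono-ether and the by-products differ enough in acidity and boiling point to be removed.

Step 2
Reactants: 2 guaiacol, 3 glyoxylic acid
Product: 5 vanillin (4-hydroxy-3-methoxybenzaldehyde), via 4-hydroxy-3-methoxymandelic acid 4 (not isolated)
Conditions: aq. NaOH, 30 °C; then CuSO4 (cat.), air, aq. NaOH, 95 °C; H2SO4 to pH 3
Reagents that add atoms: none
Why: Electrophilic aromatic hydroxyalkylation para to the phenoxide, followed by copper-catalysed oxidative decarboxylation of the mandelate (the guaiacol–glyoxylic acid vanillin process).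

Step 3
Reactants: 5 vanillin
Product: 6 vanillin acetate (4-formyl-2-methoxyphenyl acetate)
Conditions: Ac2O, pyridine, 23 °C
Reagents that add atoms: acetic anhydride, CC(=O)OC(C)=O
Why: O-Acetylation gives a phenol ester that tolerates boron-enolate aldol chemistry and falls off in the final LiBH4 step, so no separate deprotection is needed.

Step 4
Reactants: 7 phenol
Product: 8 2,6-dibromophenol
Conditions: Br2 (2.0 equiv), t-BuNH2 (2.0 equiv), toluene, −70 °C to 23 °C
Reagents that add atoms: bromine, BrBr
Why: Amine-mediated ortho-selective electrophilic bromination, in which the N-bromoamine is delivered to both ortho positions through hydrogen bonding to the phenol and the para position is left free.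

Step 5
Reactants: 8 2,6-dibromophenol
Product: 9 2,6-dimethoxyphenol
Conditions: NaOMe (excess), CuI (10 mol%), DMF–MeOH, 110 °C; acidic work-up
Reagents that add atoms: sodium methoxide, C[O-].[Na+]
Why: Copper-catalysed Ullmann-type methoxylation of aryl bromides, the same transformation used to turn bromophenols into guaiacyl and syringyl ethers.

Step 6
Reactants: 10 bromoacetyl bromide
Product: 11 (4R)-4-benzyl-3-(bromoacetyl)-1,3-oxazolidin-2-one
Conditions: (R)-4-benzyl-1,3-oxazolidin-2-one, n-BuLi, THF, −78 °C; then 10, −78 to 0 °C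
Reagents that add atoms: (R)-4-benzyl-1,3-oxazolidin-2-one, O=C1OC[C@@H](Cc2ccccc2)N1
Why: N-Acylation of the lithiated oxazolidinone, which reacts at the acyl bromide far faster than at the alkyl bromide.

Step 7
Reactants: 5 vanillin, 11 (4R)-4-benzyl-3-(bromoacetyl)-1,3-oxazolidin-2-one
Product: 12 3-methoxy-4-[2-oxo-2-(Xc)ethoxy]benzaldehyde
Conditions: K2CO3, acetone, 23 °C
Reagents that add atoms: none
Why: Williamson ether synthesis by SN2 attack of the weakly basic vanillin phenoxide on the activated α-bromo imide, leaving the aldehyde and the imide untouched.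

Step 8
Reactants: 13 rac-but-3-ene-1,2-diol, 14 (Z)-but-2-ene-1,4-diol
Product: 15 rac-(E)-pent-3-ene-1,2,5-triol
Conditions: 14 (3 equiv), second-generation Hoveyda–Grubbs catalyst RuCl2(H2IMes)(=CH-C6H4-2-OiPr), C31H38Cl2N2ORu (2 mol%), THF, 40 °C
Reagents that add atoms: none
Why: Olefin cross-metathesis of a terminal alkene with excess internal allylic diol, which tolerates free hydroxyls and gives the E-alkene under thermodynamic control.

Step 9
Reactants: 12 3-methoxy-4-[2-oxo-2-(Xc)ethoxy]benzaldehyde, 15 rac-(E)-pent-3-ene-1,2,5-triol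
Product: 18 (1S,2R,5S)-2-G-3,7-dioxabicyclo[3.3.0]octan-6-ol (anomeric mixture), via dioxolane acetal 16 (not isolated), via trans-hydroxy aldehyde 17 (not isolated)
Conditions: (S,S)-IDPi acid C74H33F30N3O8P2S2 (imidodiphosphorimidate from two (S)-3,3′-bis[3,5-bis(trifluoromethyl)phenyl]-BINOL units, N-triflyl; 5 mol%), 5 Å MS, CHCl3, 25 °C; then DBU (1,8-diazabicyclo[5.4.0]undec-7-ene, 20 mol%), 25 °C
Reagents that add atoms: none
Why: Proposed new method: an enantioconvergent, Brønsted-acid-catalysed Prins–pinacol ring contraction, in which the acid condenses 12 with rac-15 to dioxolane 16 and ionises it to an (E)-oxocarbenium ion held in the confined chiral anion; the (E)-alkene attacks through a chair with aryl and CH2OH both equatorial (hence 7,8-trans, with the catalyst choosing the face pairing and so setting C7 as R and C8 as S), and the resulting tetrahydropyranyl cation collapses by pinacol 1,2-shift of the ring CH2–O carbon, contracting the six-membered ring to the oxolane and turning the carbinol carbon into the formyl group, which erases the only stereocentre of the diol so that both enantiomers of 15 converge on 17; DBU then epimerises the formyl-bearing carbon through the enol and the cis isomer is trapped as lactol 18 (ring B); the closest known reactions are the Lewis-acid Prins–pinacol rearrangement of allylic diol acetals to 3-acyltetrahydrofurans and IDPi-catalysed asymmetric Prins cyclisations.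

Step 10
Reactants: 18 (1S,2R,5S)-2-G-3,7-dioxabicyclo[3.3.0]octan-6-ol, 9 2,6-dimethoxyphenol
Product: 20 (1S,2R,5S,6R)-2-G-6-(4-acetoxy-3,5-dimethoxyphenyl)-3,7-dioxabicyclo[3.3.0]octane, via free phenol 19 (not isolated)
Conditions: 9 (2 equiv), Sc(OTf)3 (10 mol%), 4 Å MS, CH2Cl2–MeCN, −20 to 0 °C; then pyridine, Ac2O, 4-(dimethylamino)pyridine (cat.), 23 °C
Reagents that add atoms: acetic anhydride, CC(=O)OC(C)=O
Why: Friedel–Crafts C-arylation (aryl C-glycosylation type, the reactivity that turns sesamolin into sesaminol) of the cyclic oxocarbenium ion from the lactol by the carbon para to the phenol OH, with attack on the convex face of the cis-fused bicycle placing the aryl group exo (C7′ = R); the free phenol is acetylated in the same flask.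

Step 11
Reactants: 20 (1S,2R,5S,6R)-2-G-6-(4-acetoxy-3,5-dimethoxyphenyl)-3,7-dioxabicyclo[3.3.0]octane, 6 vanillin acetate
Product: 21 syn-aldol adduct, the Xc imide of (2R,3S)-3-(4-acetoxy-3-methoxyphenyl)-3-hydroxy-2-aryloxypropanoic acid (aryl = the furofuran guaiacyl ring of 20)
Conditions: Bu2BOTf (1.2 equiv), i-Pr2NEt (1.4 equiv), CH2Cl2, −78 to 0 °C; then 6, −78 to 0 °C; pH 7 buffer, MeOH
Reagents that add atoms: none
Why: Evans syn-glycolate aldol through the (Z)-boron enolate and a Zimmerman–Traxler chair, in which the (R)-benzyl auxiliary directs the aldehyde to one enolate face and sets both side-chain centres as the threo pair that becomes (7S,8S).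

Step 12
Reactants: 21 syn-aldol adduct
Product: 22 target, (1S,2R,5S,6R)-2-{4-[(1S,2S)-1,3-dihydroxy-1-(4-hydroxy-3-methoxyphenyl)propan-2-yloxy]-3-methoxyphenyl}-6-(4-hydroxy-3,5-dimethoxyphenyl)-3,7-dioxabicyclo[3.3.0]octane
Conditions: LiBH4 (excess), THF–MeOH, 0 to 23 °C
Reagents that add atoms: none
Why: Reductive cleavage of the N-acyl oxazolidinone at the exocyclic carbonyl gives the primary alcohol, and the same hydride cleaves both aryl acetates, with no stereocentre touched and no hydrogenolysis conditions that would open the benzylic furofuran ethers.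

**Compound list**
1 | catechol | Oc1ccccc1O | starting material
2 | guaiacol | COc1ccccc1O | intermediate
3 | glyoxylic acid | O=CC(=O)O | starting material
4 | rac-4-hydroxy-3-methoxymandelic acid | COc1cc(C(O)C(=O)O)ccc1O | intermediate
5 | vanillin | COc1cc(C=O)ccc1O | intermediate
6 | vanillin acetate | COc1cc(C=O)ccc1OC(C)=O | intermediate
7 | phenol | Oc1ccccc1 | starting material
8 | 2,6-dibromophenol | Oc1c(Br)cccc1Br | intermediate
9 | 2,6-dimethoxyphenol | COc1cccc(OC)c1O | intermediate
10 | bromoacetyl bromide | BrCC(Br)=O | starting material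
11 | (4R)-4-benzyl-3-(bromoacetyl)-1,3-oxazolidin-2-one | O=C1OC[C@@H](Cc2ccccc2)N1C(=O)CBr | intermediate
12 | 3-methoxy-4-[2-oxo-2-(Xc)ethoxy]benzaldehyde | COc1cc(C=O)ccc1OCC(=O)N1[C@H](Cc2ccccc2)COC1=O | intermediate
13 | rac-but-3-ene-1,2-diol | OCC(O)C=C | starting material
14 | (Z)-but-2-ene-1,4-diol | OC/C=C\CO | starting material
15 | rac-(E)-pent-3-ene-1,2,5-triol | OC/C=C/C(O)CO | intermediate
16 | 2-G-4-[(E)-3-hydroxyprop-1-enyl]-1,3-dioxolane (mixture of ring stereoisomers) | COc1cc(C2OCC(/C=C/CO)O2)ccc1OCC(=O)N1[C@H](Cc2ccccc2)COC1=O | intermediate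
17 | (3R,4S,5R)-4-(hydroxymethyl)-5-G-oxolane-3-carbaldehyde | COc1cc([C@@H]2OC[C@H](C=O)[C@H]2CO)ccc1OCC(=O)N1[C@H](Cc2ccccc2)COC1=O | intermediate
18 | (1S,2R,5S)-2-G-3,7-dioxabicyclo[3.3.0]octan-6-ol (anomeric mixture) | COc1cc([C@@H]2OC[C@@H]3[C@H]2COC3O)ccc1OCC(=O)N1[C@H](Cc2ccccc2)COC1=O | intermediate
19 | (1S,2R,5S,6R)-2-G-6-(4-hydroxy-3,5-dimethoxyphenyl)-3,7-dioxabicyclo[3.3.0]octane | COc1cc([C@@H]2OC[C@@H]3[C@H]2CO[C@H]3c2cc(OC)c(O)c(OC)c2)ccc1OCC(=O)N1[C@H](Cc2ccccc2)COC1=O | intermediate
20 | (1S,2R,5S,6R)-2-G-6-(4-acetoxy-3,5-dimethoxyphenyl)-3,7-dioxabicyclo[3.3.0]octane | COc1cc([C@@H]2OC[C@@H]3[C@H]2CO[C@H]3c2cc(OC)c(OC(C)=O)c(OC)c2)ccc1OCC(=O)N1[C@H](Cc2ccccc2)COC1=O | intermediate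
21 | syn-aldol adduct, Xc imide of (2R,3S)-3-(4-acetoxy-3-methoxyphenyl)-3-hydroxy-2-aryloxypropanoic acid | COc1cc([C@H](O)[C@H](C(=O)N2[C@H](Cc3ccccc3)COC2=O)Oc2ccc([C@@H]3OC[C@@H]4[C@H]3CO[C@H]4c3cc(OC)c(OC(C)=O)c(OC)c3)cc2OC)ccc1OC(C)=O | intermediate
22 | target, (1S,2R,5S,6R)-2-{4-[(1S,2S)-1,3-dihydroxy-1-(4-hydroxy-3-methoxyphenyl)propan-2-yloxy]-3-methoxyphenyl}-6-(4-hydroxy-3,5-dimethoxyphenyl)-3,7-dioxabicyclo[3.3.0]octane | COc1cc([C@H](O)[C@H](CO)Oc2ccc([C@@H]3OC[C@@H]4[C@H]3CO[C@H]4c3cc(OC)c(O)c(OC)c3)cc2OC)ccc1O | target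

**Totals and weak points**
Total step count: 12. Longest linear sequence: 7 steps (1, 2, 7, 9, 10, 11, 12).

Most likely to fail, first: step 9, the proposed new reaction. The alkene carries two allylic oxygens and the oxocarbenium ion is stabilised by the electron-rich ring, so the Prins step may be slow. The catalyst may also turn over only one enantiomer of 15, giving a kinetic resolution instead of convergence.

Second: step 10. The risks are attack at a ring carbon other than the one para to OH, and acid-promoted epimerisation or opening of the very electron-rich benzylic ether once formed. The fallback sets out from 9 and 18 and comes back at 20, delivering the aryl group as a pre-metalated nucleophile of fixed regiochemistry. Compound 9 is brominated (NBS, MeCN, 0 °C) to 4-bromo-2,6-dimethoxyphenol F1 and silylated (TBSCl, imidazole) to its tert-butyldimethylsilyl ether F2. Bromine–lithium exchange (n-BuLi, THF, −78 °C) and ZnBr2 give the arylzinc bromide F3. Lactol 18 is acetylated (Ac2O, pyridine) to the anomeric acetate F4, which is ionised with TMSOTf at −78 °C in the presence of F3 (α-acetoxy-ether/organozinc oxocarbenium coupling, addition on the convex face) to give the silyl-protected furofuran F5. Bu4NF/AcOH and then Ac2O/pyridine give 20 through 19.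

Third: step 11. The risks are incomplete enolisation or low facial control on a large substrate carrying two aryl acetates, and retro-aldol on work-up.

**Further compounds**
F1 | step 10 | 4-bromo-2,6-dimethoxyphenol | COc1cc(Br)cc(OC)c1O
F2 | step 10 | (4-bromo-2,6-dimethoxyphenoxy)(tert-butyl)dimethylsilane | COc1cc(Br)cc(OC)c1O[Si](C)(C)C(C)(C)C
F3 | step 10 | [4-(tert-butyldimethylsilyloxy)-3,5-dimethoxyphenyl]zinc bromide | COc1cc([Zn]Br)cc(OC)c1O[Si](C)(C)C(C)(C)C
F4 | step 10 | (1S,2R,5S)-2-G-3,7-dioxabicyclo[3.3.0]octan-6-yl acetate | COc1cc([C@@H]2OC[C@@H]3[C@H]2COC3OC(C)=O)ccc1OCC(=O)N1[C@H](Cc2ccccc2)COC1=O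
F5 | step 10 | (1S,2R,5S,6R)-2-G-6-[4-(tert-butyldimethylsilyloxy)-3,5-dimethoxyphenyl]-3,7-dioxabicyclo[3.3.0]octane | COc1cc([C@@H]2OC[C@@H]3[C@H]2CO[C@H]3c2cc(OC)c(O[Si](C)(C)C(C)(C)C)c(OC)c2)ccc1OCC(=O)N1[C@H](Cc2ccccc2)COC1=O
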